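**Retrosynthetic overview** (MOM = methoxymethyl; lavandulyl = 5-methyl-2-(prop-1-en-2-yl)hex-4-en-1-yl)
- Target 27 comes from its tetra-MOM ether 3-O-methoxyacetate 25 by two mild deprotections; the C4 ketone of 25 comes from a C4 methyl ether (24) by DDQ oxidation.
- Key disconnection: ring C of 24 is cut at O1–C2 and C3–C4, a hetero-Diels–Alder reaction between the oxadiene O1=C8a–C4a=C4 (an α-methoxy-ortho-quinone methide of ring A, made in the flask from salicylaldehyde 16) and the C2=C3 enol ester 22.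
- Enabling feature: O1 and C4 are ortho substituents of ring A, so ring A is a masked ortho-quinone methide; C2 carries the 2,4-dioxygenated ring B (ortho/para donors that stabilise positive charge at C2) and C3 carries oxygen, so the C2–C3 unit is an electron-rich β-acyloxystyrene with C3 as its nucleophilic end.
- Ring A (16): 2,4,6-trihydroxybenzaldehyde, bis-MOM ether, Br at the later C8 and I at the later C6, B-alkyl Suzuki coupling (hydrated prenyl chain), then Negishi coupling with (S)-lavandulyl iodide 14 (stereocentre from an auxiliary-controlled deconjugative alkylation). Ring B fragment (22): 2,4-dihydroxybenzaldehyde through an E-alkenylboron compound.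
- Ring order: rings A and B are bought as benzenes; ring C is the only ring formed (step 14).

Key step: step 14

Remark: the sense of induction of the chiral acid in step 14 cannot be predicted with certainty, so the (R)-acid is written and its mirror image would be used if a model reaction showed the opposite sense.

**Step 1**
Reactants: 1 2,4,6-trihydroxybenzaldehyde
Product: 2 2-hydroxy-4,6-bis(methoxymethoxy)benzaldehyde
Conditions: MOMCl (2.1 equiv), i-Pr2NEt, CH2Cl2, 0 °C to rt
Reagents that add atoms: chloromethyl methyl ether, COCCl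
Why: Williamson-type O-alkylation should take the two hydroxyls that are not hydrogen-bonded to the formyl group and leave the chelated 2-OH (the later O1) free.

**Step 2**
Reactants: 2 2-hydroxy-4,6-bis(methoxymethoxy)benzaldehyde
Product: 3 3-bromo-2-hydroxy-4,6-bis(methoxymethoxy)benzaldehyde
Conditions: NBS (1.0 equiv), CH2Cl2, −20 to 0 °C
Reagents that add atoms: N-bromosuccinimide, O=C1CCC(=O)N1Br
Why: Electrophilic aromatic bromination should go to C3, ortho to the free phenol and less hindered than C5 between the two MOM ethers, which marks the later C8.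

**Step 3**
Reactants: 3 3-bromo-2-hydroxy-4,6-bis(methoxymethoxy)benzaldehyde
Product: 4 3-bromo-2-hydroxy-5-iodo-4,6-bis(methoxymethoxy)benzaldehyde
Conditions: NIS (1.1 equiv), cat. CF3CO2H, MeCN, 0 °C to rt
Reagents that add atoms: N-iodosuccinimide, O=C1CCC(=O)N1I
Why: Electrophilic aromatic iodination of the only ring position left (C5, para to the phenol) gives two different halogens for two successive couplings.

**Step 4**
Reactants: 5 2-methylbut-3-en-2-ol; 4 3-bromo-2-hydroxy-5-iodo-4,6-bis(methoxymethoxy)benzaldehyde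
Product: 7 3-bromo-2-hydroxy-5-(3-hydroxy-3-methylbutyl)-4,6-bis(methoxymethoxy)benzaldehyde, via B-alkyl-9-BBN 6 (not isolated)
Conditions: 9-BBN-H (slightly less than 1 equiv per 5), THF, 0 °C to rt; then 4, Pd(dppf)Cl2 (5 mol %), aq K3PO4, THF/DMF, 50 °C
Reagents that add atoms: 9-borabicyclo[3.3.1]nonane, B1C2CCCC1CCC2 (stays in intermediate 6 only)
Why: Anti-Markovnikov hydroboration followed by B-alkyl Suzuki–Miyaura coupling, selective for the C–I bond over the C–Br bond because of faster oxidative addition, should install the hydrated prenyl chain before any other alkene is present.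

**Step 5**
Reactants: 8 (4S)-4-benzyl-1,3-oxazolidin-2-one; 9 3-methylbut-2-enoyl chloride
Product: 10 (4S)-4-benzyl-3-(3-methylbut-2-enoyl)-1,3-oxazolidin-2-one
Conditions: n-BuLi, THF, −78 °C; then 9, −78 to 0 °C
Reagents that add atoms: none
Why: N-acylation of the lithiated oxazolidinone is the standard way to an N-acyl oxazolidinone.

**Step 6**
Reactants: 10 (4S)-4-benzyl-3-(3-methylbut-2-enoyl)-1,3-oxazolidin-2-one; 11 1-bromo-3-methylbut-2-ene
Product: 12 (4S)-4-benzyl-3-[(2S)-5-methyl-2-(prop-1-en-2-yl)hex-4-enoyl]-1,3-oxazolidin-2-one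
Conditions: NaN(SiMe3)2 (1.1 equiv), THF, −78 °C; then 11, −78 to −40 °C
Reagents that add atoms: none
Why: γ-Deprotonation gives the chelated Z-dienolate, which should be alkylated at the α-carbon on the face opposite to the benzyl group (Evans asymmetric alkylation in its deconjugative form), and this sets the lavandulyl stereocentre.

**Step 7**
Reactants: 12 (4S)-4-benzyl-3-[(2S)-5-methyl-2-(prop-1-en-2-yl)hex-4-enoyl]-1,3-oxazolidin-2-one
Product: 13 (2S)-5-methyl-2-(prop-1-en-2-yl)hex-4-en-1-ol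
Conditions: LiBH4, H2O (1 equiv), Et2O, 0 °C
Reagents that add atoms: none
Why: Reductive cleavage of the N-acyl oxazolidinone to the primary alcohol is not basic, so the β,γ-unsaturated stereocentre should survive, and the auxiliary is returned.

**Step 8**
Reactants: 13 (2S)-5-methyl-2-(prop-1-en-2-yl)hex-4-en-1-ol
Product: 14 (3S)-3-(iodomethyl)-2,6-dimethylhepta-1,5-diene
Conditions: I2, PPh3, imidazole, CH2Cl2, 0 °C to rt
Reagents that add atoms: iodine, [I][I]
Why: Appel-type iodination of a primary alcohol does not involve the stereocentre.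

**Step 9**
Reactants: 14 (3S)-3-(iodomethyl)-2,6-dimethylhepta-1,5-diene; 7 3-bromo-2-hydroxy-5-(3-hydroxy-3-methylbutyl)-4,6-bis(methoxymethoxy)benzaldehyde
Product: 16 2-hydroxy-5-(3-hydroxy-3-methylbutyl)-4,6-bis(methoxymethoxy)-3-[(2R)-5-methyl-2-(prop-1-en-2-yl)hex-4-en-1-yl]benzaldehyde, via lavandulylzinc iodide 15 (not isolated)
Conditions: Zn dust, LiCl, THF, 40 °C; then 7, Pd(OAc)2 (3 mol %), SPhos (6 mol %), THF/NMP, 50 °C, slow addition of 15 (1.5 equiv)
Reagents that add atoms: zinc, [Zn] (stays in intermediate 15 only)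
Why: Zinc insertion into the primary iodide and Negishi coupling with the remaining aryl bromide should work because an alkylzinc halide tolerates the aldehyde and the free hydroxyls and the bulky biarylphosphine favours reductive elimination over β-hydride elimination; the stereocentre is not touched.

**Step 10**
Reactants: 17 2,4-dihydroxybenzaldehyde
Product: 18 2,4-bis(methoxymethoxy)benzaldehyde
Conditions: MOMCl (2.5 equiv), i-Pr2NEt, CH2Cl2, reflux
Reagents that add atoms: chloromethyl methyl ether, COCCl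
Why: Exhaustive Williamson-type O-alkylation of both phenols.

**Step 11**
Reactants: 18 2,4-bis(methoxymethoxy)benzaldehyde; 19 2-(dichloromethyl)-4,4,5,5-tetramethyl-1,3,2-dioxaborolane
Product: 20 2-{(E)-2-[2,4-bis(methoxymethoxy)phenyl]ethenyl}-4,4,5,5-tetramethyl-1,3,2-dioxaborolane
Conditions: CrCl2 (8 equiv), LiI (4 equiv), THF, rt
Reagents that add atoms: none
Why: Takai–Utimoto borylolefination through a geminal dichromium species should give the E-alkenylboronate from the aryl aldehyde.

**Step 12**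
Reactants: 20 2-{(E)-2-[2,4-bis(methoxymethoxy)phenyl]ethenyl}-4,4,5,5-tetramethyl-1,3,2-dioxaborolane
Product: 21 potassium {(E)-2-[2,4-bis(methoxymethoxy)phenyl]ethenyl}trifluoroborate
Conditions: KHF2 (4 equiv), MeOH/H2O, rt
Reagents that add atoms: potassium hydrogen difluoride, [K+].[F-].F
Why: Standard conversion of a pinacol boronate into the trifluoroborate salt, with the alkene geometry kept.

**Step 13**
Reactants: 21 potassium {(E)-2-[2,4-bis(methoxymethoxy)phenyl]ethenyl}trifluoroborate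
Product: 22 (E)-2-[2,4-bis(methoxymethoxy)phenyl]ethenyl methoxyacetate
Conditions: methoxyacetic acid (2 equiv), CuBr (10 mol %), DMAP (20 mol %), 4 Å MS, O2 (1 atm), MeCN, 40 °C
Reagents that add atoms: methoxyacetic acid, COCC(=O)O
Why: Copper-catalysed oxidative C–O coupling of an alkenyltrifluoroborate with a carboxylic acid (Chan–Lam type) should give the enol ester with retention of the E geometry; the methoxyacetyl group is chosen because it can later be removed without base.

**Step 14**
Reactants: 16 2-hydroxy-5-(3-hydroxy-3-methylbutyl)-4,6-bis(methoxymethoxy)-3-[(2R)-5-methyl-2-(prop-1-en-2-yl)hex-4-en-1-yl]benzaldehyde; 22 (E)-2-[2,4-bis(methoxymethoxy)phenyl]ethenyl methoxyacetate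
Product: 24 (2R,3S,4R)-2-[2,4-bis(methoxymethoxy)phenyl]-6-(3-hydroxy-3-methylbutyl)-4-methoxy-5,7-bis(methoxymethoxy)-8-[(2R)-5-methyl-2-(prop-1-en-2-yl)hex-4-en-1-yl]-3,4-dihydro-2H-chromen-3-yl methoxyacetate (2,3-trans and 2,4-cis), via dimethyl acetal 23 (not isolated)
Conditions: 16, HC(OMe)3 (3 equiv), (R)-3,3'-bis(2,4,6-triisopropylphenyl)-1,1'-binaphthyl-2,2'-diyl N-(trifluoromethylsulfonyl)phosphoramide (10 mol %), CH2Cl2, 0 °C; volatiles removed; then 22 (1.5 equiv), 5 Å MS, toluene, −40 to 0 °C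
Reagents that add atoms: trimethyl orthoformate, COC(OC)OC
Why: Proposed new method: the chiral acid should ionise acetal 23 to an α-methoxy-ortho-quinone methide/oxocarbenium ion pair (O1=C8a–C4a=C4), which adds the electron-rich E-enol ester 22 in an inverse-electron-demand hetero-Diels–Alder reaction, C4 bonding to C3 and O1 to C2. The closest known reaction types are the N-triflylphosphoramide-catalysed [4+2] cycloaddition of ortho-quinone methides with styrenes and the Lewis-acid-mediated chroman synthesis from salicylaldehydes, orthoformates and alkenes. Ring C is closed in a [4+2] mode; in the stepwise limit this is a 6-endo capture of the 2,4-dialkoxybenzyl cation by the phenolic oxygen, assisted by the neighbouring acyloxy group. C2 and C3 should come out trans because the E geometry of 22 is transferred suprafacially (the acyloxonium path leads to the same result), and their absolute configuration should be fixed by the chiral phosphoramide anion, hydrogen-bonded to O1–H, which shields one face of the oxadiene with the aryl group endo; C4 (written 2,4-cis) is erased in step 15. The step needs regioselectivity, which the ortho/para alkoxy donors of ring B secure by making C3 the nucleophilic end despite its acyloxy group; site selectivity between O1 and O5, which the MOM group on O5 secures; and chemoselectivity over the side-chain alkenes, which are far less nucleophilic than the alkoxystyrene.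

**Step 15**
Reactants: 24 (2R,3S,4R)-2-[2,4-bis(methoxymethoxy)phenyl]-6-(3-hydroxy-3-methylbutyl)-4-methoxy-5,7-bis(methoxymethoxy)-8-[(2R)-lavandulyl]-3,4-dihydro-2H-chromen-3-yl methoxyacetate
Product: 25 (2R,3R)-2-[2,4-bis(methoxymethoxy)phenyl]-6-(3-hydroxy-3-methylbutyl)-5,7-bis(methoxymethoxy)-8-[(2R)-5-methyl-2-(prop-1-en-2-yl)hex-4-en-1-yl]-4-oxo-3,4-dihydro-2H-chromen-3-yl methoxyacetate
Conditions: DDQ (1.5 equiv), CH2Cl2/pH 7 buffer (10:1), 0 °C
Reagents that add atoms: water, O
Why: Oxidative cleavage of an electron-rich benzylic methyl ether by DDQ (hydride abstraction at C4, hydration of the oxocarbenium ion, loss of methanol) should unmask the C4 ketone without touching C2 and C3, whose trans arrangement is also the thermodynamic one.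

**Step 16**
Reactants: 25 (2R,3R)-2-[2,4-bis(methoxymethoxy)phenyl]-6-(3-hydroxy-3-methylbutyl)-5,7-bis(methoxymethoxy)-8-[(2R)-lavandulyl]-4-oxo-3,4-dihydro-2H-chromen-3-yl methoxyacetate
Product: 26 (2R,3R)-2-[2,4-bis(methoxymethoxy)phenyl]-3-hydroxy-6-(3-hydroxy-3-methylbutyl)-5,7-bis(methoxymethoxy)-8-[(2R)-5-methyl-2-(prop-1-en-2-yl)hex-4-en-1-yl]-2,3-dihydro-4H-chromen-4-one
Conditions: Yb(OTf)3 (20 mol %), MeOH, 0 °C to rt
Reagents that add atoms: none
Why: Lanthanide-triflate-catalysed methanolysis, selective for the chelating methoxyacetate, should free the 3-OH without base, so that ring C is not opened and C2 is not epimerised.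

**Step 17**
Reactants: 26 (2R,3R)-2-[2,4-bis(methoxymethoxy)phenyl]-3-hydroxy-6-(3-hydroxy-3-methylbutyl)-5,7-bis(methoxymethoxy)-8-[(2R)-lavandulyl]-2,3-dihydro-4H-chromen-4-one
Product: 27 (2R,3R)-2-(2,4-dihydroxyphenyl)-3,5,7-trihydroxy-6-(3-hydroxy-3-methylbutyl)-8-[(2R)-5-methyl-2-(prop-1-en-2-yl)hex-4-en-1-yl]-2,3-dihydro-4H-chromen-4-one (target)
Conditions: ZnBr2 (6 equiv), n-PrSH (10 equiv), CH2Cl2, 0 °C, short reaction time
Reagents that add atoms: none
Why: Lewis-acid-assisted transfer of the four methoxymethyl groups to the thiol should cleave the aryl MOM ethers within minutes under aprotic conditions, which spares the tertiary alcohol, the side-chain alkenes and the acid- and base-sensitive dihydroflavonol.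

**Compound list**
1 | 2,4,6-trihydroxybenzaldehyde | O=Cc1c(O)cc(O)cc1O | starting material
2 | 2-hydroxy-4,6-bis(methoxymethoxy)benzaldehyde | COCOc1cc(O)c(C=O)c(OCOC)c1 | intermediate
3 | 3-bromo-2-hydroxy-4,6-bis(methoxymethoxy)benzaldehyde | COCOc1cc(OCOC)c(C=O)c(O)c1Br | intermediate
4 | 3-bromo-2-hydroxy-5-iodo-4,6-bis(methoxymethoxy)benzaldehyde | COCOc1c(I)c(OCOC)c(C=O)c(O)c1Br | intermediate
5 | 2-methylbut-3-en-2-ol | C=CC(C)(C)O | starting material
6 | 4-(9-borabicyclo[3.3.1]nonan-9-yl)-2-methylbutan-2-ol | CC(C)(O)CCB1C2CCCC1CCC2 | intermediate (not isolated)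
7 | 3-bromo-2-hydroxy-5-(3-hydroxy-3-methylbutyl)-4,6-bis(methoxymethoxy)benzaldehyde | COCOc1c(CCC(C)(C)O)c(OCOC)c(C=O)c(O)c1Br | intermediate
8 | (4S)-4-benzyl-1,3-oxazolidin-2-one | O=C1N[C@@H](Cc2ccccc2)CO1 | starting material
9 | 3-methylbut-2-enoyl chloride | CC(C)=CC(=O)Cl | starting material
10 | (4S)-4-benzyl-3-(3-methylbut-2-enoyl)-1,3-oxazolidin-2-one | CC(C)=CC(=O)N1[C@@H](Cc2ccccc2)COC1=O | intermediate
11 | 1-bromo-3-methylbut-2-ene | CC(C)=CCBr | starting material
12 | (4S)-4-benzyl-3-[(2S)-5-methyl-2-(prop-1-en-2-yl)hex-4-enoyl]-1,3-oxazolidin-2-one | C=C(C)[C@H](CC=C(C)C)C(=O)N1[C@@H](Cc2ccccc2)COC1=O | intermediate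
13 | (2S)-5-methyl-2-(prop-1-en-2-yl)hex-4-en-1-ol ((S)-lavandulol) | C=C(C)[C@H](CC=C(C)C)CO | intermediate
14 | (3S)-3-(iodomethyl)-2,6-dimethylhepta-1,5-diene ((S)-lavandulyl iodide) | C=C(C)[C@H](CC=C(C)C)CI | intermediate
15 | [(2S)-5-methyl-2-(prop-1-en-2-yl)hex-4-en-1-yl]zinc iodide | C=C(C)[C@H](CC=C(C)C)C[Zn]I | intermediate (not isolated)
16 | 2-hydroxy-5-(3-hydroxy-3-methylbutyl)-4,6-bis(methoxymethoxy)-3-[(2R)-5-methyl-2-(prop-1-en-2-yl)hex-4-en-1-yl]benzaldehyde | C=C(C)[C@H](CC=C(C)C)Cc1c(OCOC)c(CCC(C)(C)O)c(OCOC)c(C=O)c1O | intermediate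
17 | 2,4-dihydroxybenzaldehyde | O=Cc1ccc(O)cc1O | starting material
18 | 2,4-bis(methoxymethoxy)benzaldehyde | COCOc1ccc(C=O)c(OCOC)c1 | intermediate
19 | 2-(dichloromethyl)-4,4,5,5-tetramethyl-1,3,2-dioxaborolane | ClC(Cl)B1OC(C)(C)C(C)(C)O1 | starting material
20 | 2-{(E)-2-[2,4-bis(methoxymethoxy)phenyl]ethenyl}-4,4,5,5-tetramethyl-1,3,2-dioxaborolane | COCOc1ccc(/C=C/B2OC(C)(C)C(C)(C)O2)c(OCOC)c1 | intermediate
21 | potassium {(E)-2-[2,4-bis(methoxymethoxy)phenyl]ethenyl}trifluoroborate | COCOc1ccc(/C=C/[B-](F)(F)F)c(OCOC)c1.[K+] | intermediate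
22 | (E)-2-[2,4-bis(methoxymethoxy)phenyl]ethenyl methoxyacetate | COCOc1ccc(/C=C/OC(=O)COC)c(OCOC)c1 | intermediate
23 | 2-(dimethoxymethyl)-4-(3-hydroxy-3-methylbutyl)-3,5-bis(methoxymethoxy)-6-[(2R)-5-methyl-2-(prop-1-en-2-yl)hex-4-en-1-yl]phenol | C=C(C)[C@H](CC=C(C)C)Cc1c(OCOC)c(CCC(C)(C)O)c(OCOC)c(C(OC)OC)c1O | intermediate (not isolated)
24 | (2R,3S,4R)-2-[2,4-bis(methoxymethoxy)phenyl]-6-(3-hydroxy-3-methylbutyl)-4-methoxy-5,7-bis(methoxymethoxy)-8-[(2R)-5-methyl-2-(prop-1-en-2-yl)hex-4-en-1-yl]-3,4-dihydro-2H-chromen-3-yl methoxyacetate | C=C(C)[C@H](CC=C(C)C)Cc1c(OCOC)c(CCC(C)(C)O)c(OCOC)c2c1O[C@H](c1ccc(OCOC)cc1OCOC)[C@@H](OC(=O)COC)[C@@H]2OC | intermediate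
25 | (2R,3R)-2-[2,4-bis(methoxymethoxy)phenyl]-6-(3-hydroxy-3-methylbutyl)-5,7-bis(methoxymethoxy)-8-[(2R)-5-methyl-2-(prop-1-en-2-yl)hex-4-en-1-yl]-4-oxo-3,4-dihydro-2H-chromen-3-yl methoxyacetate | C=C(C)[C@H](CC=C(C)C)Cc1c(OCOC)c(CCC(C)(C)O)c(OCOC)c2c1O[C@H](c1ccc(OCOC)cc1OCOC)[C@@H](OC(=O)COC)C2=O | intermediate
26 | (2R,3R)-2-[2,4-bis(methoxymethoxy)phenyl]-3-hydroxy-6-(3-hydroxy-3-methylbutyl)-5,7-bis(methoxymethoxy)-8-[(2R)-5-methyl-2-(prop-1-en-2-yl)hex-4-en-1-yl]-2,3-dihydro-4H-chromen-4-one | C=C(C)[C@H](CC=C(C)C)Cc1c(OCOC)c(CCC(C)(C)O)c(OCOC)c2c1O[C@H](c1ccc(OCOC)cc1OCOC)[C@@H](O)C2=O | intermediate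
27 | (2R,3R)-2-(2,4-dihydroxyphenyl)-3,5,7-trihydroxy-6-(3-hydroxy-3-methylbutyl)-8-[(2R)-5-methyl-2-(prop-1-en-2-yl)hex-4-en-1-yl]-2,3-dihydro-4H-chromen-4-one | C=C(C)[C@H](CC=C(C)C)Cc1c(O)c(CCC(C)(C)O)c(O)c2c1O[C@H](c1ccc(O)cc1O)[C@@H](O)C2=O | target

**Totals**
Total step count: 17. Longest linear sequence: 9 steps (steps 1–4, 9, 14–17; the lavandulyl branch, steps 5–9 and 14–17, is equally long).

**Steps most likely to fail**

Step 14 (the proposed new method). The chiral ion pair may not discriminate the two faces well enough in the C–C bond formation. Acid-promoted side reactions may also outrun the cycloaddition: addition of methanol to the enol ester, or cyclisation of O1–H onto the isopropenyl group. The fallback uses known chemistry and closes ring C through O1–C2 only. It sets out from 16: addition of MeMgBr (THF, 0 °C) should give the 1-arylethanol F1, which MnO2 (CH2Cl2) should oxidise to the 2-hydroxyacetophenone F2. MOM protection of the chelated phenol (NaH, MOMCl, DMF) gives the tris-MOM acetophenone F3, and Claisen–Schmidt condensation with aldehyde 18 (KOH, EtOH) gives the E-chalcone F4. Julia–Colonna epoxidation (poly-L-leucine, urea–H2O2, DBU, THF) is expected to give the (2R,3S)-epoxy ketone F5 without touching the isolated alkenes. Dilute methanolic HCl then removes the MOM ethers, and the freed O1–H opens the epoxide at the benzylic carbon with inversion to the trans-dihydroflavonol, so that the fallback comes back to the route at 27.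

Step 9. Oxidative addition into the hindered, electron-rich C–Br bond may be slow, the phenol may protonate the alkylzinc reagent, and β-hydride elimination from the alkylpalladium intermediate may compete. The fallback replaces the zinc reagent by a boron nucleophile made by halogen–lithium exchange. It sets out from 14: t-BuLi (2 equiv, Et2O, −78 °C) and then B-methoxy-9-BBN should give the lithium alkyl(methoxy)borate F6. This is coupled with 7 in a B-alkyl Suzuki–Miyaura reaction (Pd(dppf)Cl2, K3PO4, DMF/THF, rt to 50 °C), and the fallback comes back to the route at 16.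

Step 15. DDQ may attack the electron-rich rings or the allylic positions of the side chains, or dehydrogenate C2–C3 after the ketone has formed. The fallback separates hydrolysis and oxidation. It sets out from 24: mild acid hydrolysis of the benzylic methyl ether (PPTS, wet acetone, rt) should give the 4-hydroxy compound F7 as C4 epimers. Oxidation of this benzylic alcohol with Dess–Martin periodinane (NaHCO3, CH2Cl2, 0 °C) comes back to the route at 25.

**Further compounds**
F1 | step 14 | 1-{2-hydroxy-5-(3-hydroxy-3-methylbutyl)-4,6-bis(methoxymethoxy)-3-[(2R)-5-methyl-2-(prop-1-en-2-yl)hex-4-en-1-yl]phenyl}ethan-1-ol (carbinol epimers) | C=C(C)[C@H](CC=C(C)C)Cc1c(OCOC)c(CCC(C)(C)O)c(OCOC)c(C(C)O)c1O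
F2 | step 14 | 1-{2-hydroxy-5-(3-hydroxy-3-methylbutyl)-4,6-bis(methoxymethoxy)-3-[(2R)-5-methyl-2-(prop-1-en-2-yl)hex-4-en-1-yl]phenyl}ethan-1-one | C=C(C)[C@H](CC=C(C)C)Cc1c(OCOC)c(CCC(C)(C)O)c(OCOC)c(C(C)=O)c1O
F3 | step 14 | 1-{5-(3-hydroxy-3-methylbutyl)-2,4,6-tris(methoxymethoxy)-3-[(2R)-5-methyl-2-(prop-1-en-2-yl)hex-4-en-1-yl]phenyl}ethan-1-one | C=C(C)[C@H](CC=C(C)C)Cc1c(OCOC)c(CCC(C)(C)O)c(OCOC)c(C(C)=O)c1OCOC
F4 | step 14 | (E)-3-[2,4-bis(methoxymethoxy)phenyl]-1-{5-(3-hydroxy-3-methylbutyl)-2,4,6-tris(methoxymethoxy)-3-[(2R)-5-methyl-2-(prop-1-en-2-yl)hex-4-en-1-yl]phenyl}prop-2-en-1-one | C=C(C)[C@H](CC=C(C)C)Cc1c(OCOC)c(CCC(C)(C)O)c(OCOC)c(C(=O)/C=C/c2ccc(OCOC)cc2OCOC)c1OCOC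
F5 | step 14 | {(2R,3S)-3-[2,4-bis(methoxymethoxy)phenyl]oxiran-2-yl}{5-(3-hydroxy-3-methylbutyl)-2,4,6-tris(methoxymethoxy)-3-[(2R)-5-methyl-2-(prop-1-en-2-yl)hex-4-en-1-yl]phenyl}methanone | C=C(C)[C@H](CC=C(C)C)Cc1c(OCOC)c(CCC(C)(C)O)c(OCOC)c(C(=O)[C@@H]2O[C@H]2c2ccc(OCOC)cc2OCOC)c1OCOC
F6 | step 9 | lithium 9-methoxy-9-[(2S)-5-methyl-2-(prop-1-en-2-yl)hex-4-en-1-yl]-9-borabicyclo[3.3.1]nonan-9-uide | C=C(C)[C@H](CC=C(C)C)C[B-]1(OC)C2CCCC1CCC2.[Li+]
F7 | step 15 | (2R,3S)-2-[2,4-bis(methoxymethoxy)phenyl]-4-hydroxy-6-(3-hydroxy-3-methylbutyl)-5,7-bis(methoxymethoxy)-8-[(2R)-5-methyl-2-(prop-1-en-2-yl)hex-4-en-1-yl]-3,4-dihydro-2H-chromen-3-yl methoxyacetate (C4 epimers) | C=C(C)[C@H](CC=C(C)C)Cc1c(OCOC)c(CCC(C)(C)O)c(OCOC)c2c1O[C@H](c1ccc(OCOC)cc1OCOC)[C@@H](OC(=O)COC)C2O
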